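Retrosynthesis: with the three benzyl ethers and the dioxolane removed, ring C is taken back to a cyclohexane-1,3-dione blocked at C1 by an ester and is cut at C1–C2 (Michael) and C5–C6 (Claisen) into malonate 7 and α-methylene ketone 14. Malonate 7 is cut at the added ester carbon and at the bond from the stereocentre to ring B; enone 14 at its methylene carbon and at the bond from the acetoacetate carbon to the arm.
Enabling feature: ring C is a resorcinol with oxygen on C4 and C6, the stereocentre on C1 and the 3-aryl-3-oxopropyl arm on C3, which is a 4,6-disubstituted cyclohexane-1,3-dione in disguise. C1 is the malonate carbon, C6 an ester carbonyl, C5 the ketone methyl, C4 the ketone carbonyl, C3 the enone α-carbon and C2 the enone methylene; rings A, B and D (4-hydroxy-2-methoxyphenyl, 4-hydroxyphenyl, 4-hydroxybenzoyl) are spectators.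
Forward order: ring A bromide to propanal to (E)-enoate, ring B added by conjugate arylation, then malonate 7 (steps 1–5); ring D chloroketone to benzyl ether to dioxolane to alkylated acetoacetate to enone 14 (steps 6–9); the two fragments are joined and ring C, the only ring built, closes in step 10.
Endgame: ring C is dehydrogenated at C2–C3 while C1 is still quaternary, so the oxidation cannot reach the stereocentre; loss of the ester then aromatises it, and ketal hydrolysis and hydrogenolysis finish (steps 11–14).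
Stereochemistry: the single (R) centre comes from the rhodium/(R)-BINAP arylation in step 4; it is never α to a carbonyl afterwards, and the two ring centres formed in step 10 disappear on aromatisation.
Key step: step 10

Assumption: the (R)-BINAP–rhodium catalyst is taken to deliver the aryl group to the Cα-re/Cβ-si face of (E)-enoate 4, as it does with (E)-configured acyclic enones. That face gives (S)-ester 6, whose centre becomes (R) in the target once ring C outranks ring B. Should the first sample prove to be the antipode, (S)-BINAP would be used with nothing else changed.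

Step 1
Reactants: 1 4-bromo-3-methoxyphenol
Product: 2 4-(benzyloxy)-1-bromo-2-methoxybenzene
Conditions: BnBr, K2CO3, DMF, rt
Reagents that add atoms: benzyl bromide, BrCc1ccccc1
Why: Williamson etherification of the phenoxide with a benzylic halide should be clean, and the benzyl ether is chosen because it survives every later base, acid and palladium acetate step and falls in the final hydrogenolysis.

Step 2
Reactants: 2 4-(benzyloxy)-1-bromo-2-methoxybenzene
Product: 3 3-[4-(benzyloxy)-2-methoxyphenyl]propanal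
Conditions: allyl alcohol, Pd(OAc)2 (cat.), Bu4NCl, NaHCO3, DMF, 80 °C
Reagents that add atoms: allyl alcohol, C=CCO
Why: Heck arylation of allyl alcohol under ligand-free Jeffery conditions puts the aryl group on the terminal carbon, and β-hydride elimination toward the carbinol carbon gives an enol that tautomerises to the saturated aldehyde.

Step 3
Reactants: 3 3-[4-(benzyloxy)-2-methoxyphenyl]propanal
Product: 4 methyl (E)-5-[4-(benzyloxy)-2-methoxyphenyl]pent-2-enoate
Conditions: Ph3P=CHCO2Me, CH2Cl2, rt
Reagents that add atoms: methyl (triphenylphosphoranylidene)acetate, COC(=O)C=P(c1ccccc1)(c1ccccc1)c1ccccc1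
Why: Wittig olefination with a stabilised ylide should give the (E)-enoate under neutral conditions that spare the enolisable aldehyde; any minor (Z)-isomer is removed by chromatography because it would give the antipode in step 4.

Step 4
Reactants: 4 methyl (E)-5-[4-(benzyloxy)-2-methoxyphenyl]pent-2-enoate; 5 4-(benzyloxy)phenylboronic acid
Product: 6 methyl (S)-3-[4-(benzyloxy)phenyl]-5-[4-(benzyloxy)-2-methoxyphenyl]pentanoate
Conditions: [Rh(OH)((R)-BINAP)]2 (cat.), 5 (2.5 equiv), 1,4-dioxane/H2O 10:1, 50 °C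
Reagents that add atoms: none
Why: Hayashi–Miyaura asymmetric conjugate arylation, in which the aryl–rhodium species bound to (R)-BINAP inserts the (E)-enoate at its Cα-re/Cβ-si face and water protonates the rhodium enolate, sets the only stereocentre of the route as (S) in 6.

Step 5
Reactants: 6 methyl (S)-3-[4-(benzyloxy)phenyl]-5-[4-(benzyloxy)-2-methoxyphenyl]pentanoate
Product: 7 dimethyl 2-{(S)-1-[4-(benzyloxy)phenyl]-3-[4-(benzyloxy)-2-methoxyphenyl]propyl}malonate
Conditions: LiN(iPr)2 (2.1 equiv), THF, −78 °C; ClCO2Me (1.05 equiv), −78 to 0 °C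
Reagents that add atoms: methyl chloroformate, COC(=O)Cl
Why: C-acylation of the ester lithium enolate with a chloroformate gives the malonate (the second equivalent of base absorbs the more acidic product), and the stereocentre, being β to the ester, has no acidic hydrogen.

Step 6
Reactants: 8 3-chloro-1-(4-hydroxyphenyl)propan-1-one
Product: 9 1-[4-(benzyloxy)phenyl]-3-chloropropan-1-one
Conditions: BnOH, PPh3, DIAD, THF, 0 °C to rt
Reagents that add atoms: benzyl alcohol, OCc1ccccc1
Why: Mitsunobu etherification benzylates the acidic 4-acylphenol under essentially neutral conditions, which avoids the E1cB loss of HCl that carbonate bases would cause in a β-chloro ketone.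

Step 7
Reactants: 9 1-[4-(benzyloxy)phenyl]-3-chloropropan-1-one
Product: 10 2-[4-(benzyloxy)phenyl]-2-(2-chloroethyl)-1,3-dioxolane
Conditions: ethylene glycol, p-TsOH (cat.), toluene, reflux, Dean–Stark
Reagents that add atoms: ethylene glycol, OCCO
Why: Acid-catalysed ketalisation with azeotropic removal of water masks the aryl ketone, which would otherwise enolise and condense under the bases of steps 8 to 11, and the β-chloro ketone is stable to acid.

Step 8
Reactants: 10 2-[4-(benzyloxy)phenyl]-2-(2-chloroethyl)-1,3-dioxolane; 11 methyl acetoacetate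
Product: 12 methyl 2-acetyl-4-{2-[4-(benzyloxy)phenyl]-1,3-dioxolan-2-yl}butanoate (racemic)
Conditions: 11 (1.5 equiv), NaH, DMF, 0 °C; then 10, NaI (cat.), 70 °C
Reagents that add atoms: none
Why: Acetoacetic ester alkylation proceeds by SN2 attack of the sodium enolate on the primary halide, iodide catalysis making up for the chloride leaving group and excess acetoacetate suppressing dialkylation.

Step 9
Reactants: 12 methyl 2-acetyl-4-{2-[4-(benzyloxy)phenyl]-1,3-dioxolan-2-yl}butanoate
Product: 14 5-{2-[4-(benzyloxy)phenyl]-1,3-dioxolan-2-yl}-3-methylidenepentan-2-one, via keto acid 13 (not isolated)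
Conditions: KOH (1.1 equiv), MeOH/H2O, 0 °C to rt; then Et2NH·HCl, 37 % aq. CH2O, rt to 45 °C
Reagents that add atoms: formaldehyde, C=O
Why: Saponification followed by decarboxylative Mannich methylenation, in which the keto acid is aminomethylated at its α-carbon and then loses CO2 and the amine together, places the methylene group only on the carbon that carried the carboxyl, and the near-neutral medium spares the ketal.

Step 10
Reactants: 7 dimethyl 2-{(S)-1-[4-(benzyloxy)phenyl]-3-[4-(benzyloxy)-2-methoxyphenyl]propyl}malonate; 14 5-{2-[4-(benzyloxy)phenyl]-1,3-dioxolan-2-yl}-3-methylidenepentan-2-one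
Product: 16 methyl 1-{(R)-1-[4-(benzyloxy)phenyl]-3-[4-(benzyloxy)-2-methoxyphenyl]propyl}-5-(2-{2-[4-(benzyloxy)phenyl]-1,3-dioxolan-2-yl}ethyl)-2,4-dioxocyclohexane-1-carboxylate (mixture at both ring centres), via Michael adduct 15 (not isolated)
Conditions: NaOMe (1.2 equiv), MeOH/THF, 7, 0 °C; 14 (1.3 equiv) added slowly, rt; then 65 °C; AcOH quench
Reagents that add atoms: none
Why: Michael–Claisen [3+3] annulation: the sodium enolate of 7 adds through its one nucleophilic carbon to the unsubstituted methylene of 14 (C1–C2 bond), the enolate so formed is protonated by methanol and regenerated on the methyl side, and that methyl ketone enolate acylates one of the geminal esters with loss of methoxide (C5–C6 bond). The closest known reaction type is the alkoxide-mediated condensation of substituted malonates with vinyl ketones to 4-alkoxycarbonyl-cyclohexane-1,3-diones (dimedone-type synthesis). Ring C closes by a 6-(enolendo)-exo-trig acyl substitution, and the only alternative, attack of the internal enolate, would need a four-membered ring. The two ring stereocentres (C1 and C3) form without control and are both erased on aromatisation, while the side-chain centre has no acidic hydrogen under alkoxide and is carried through, its descriptor changing to (R) only because the quaternary C1 now outranks ring B. The step needs conjugate addition to outrun self-condensation of the enone, which preforming the malonate anion and slow addition of 14 should secure, and it needs the reversible steps pulled forward, which deprotonation of the acidic 1,3-dione product by methoxide provides.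

Step 11
Reactants: 16 methyl 1-{(R)-1-[4-(benzyloxy)phenyl]-3-[4-(benzyloxy)-2-methoxyphenyl]propyl}-5-(2-{2-[4-(benzyloxy)phenyl]-1,3-dioxolan-2-yl}ethyl)-2,4-dioxocyclohexane-1-carboxylate
Product: 17 methyl 1-{(R)-1-[4-(benzyloxy)phenyl]-3-[4-(benzyloxy)-2-methoxyphenyl]propyl}-5-(2-{2-[4-(benzyloxy)phenyl]-1,3-dioxolan-2-yl}ethyl)-2,4-bis(trimethylsilyloxy)cyclohexa-2,4-diene-1-carboxylate
Conditions: LiN(iPr)2 (2.3 equiv), THF, −78 to 0 °C; TMSCl (3 equiv), −78 °C to rt; pentane, filtration, used crude
Reagents that add atoms: chlorotrimethylsilane, C[Si](C)(C)Cl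
Why: Dianion formation of the cyclic 1,3-dione (the first equivalent of base removes the enol proton, the second the only remaining α-hydrogen, at C3, because C1 is quaternary) followed by O,O-silylation is the established way to 1,3-bis(silyloxy)-1,3-dienes and can give only the C3=C4/C5=C6 diene.

Step 12
Reactants: 17 methyl 1-{(R)-1-[4-(benzyloxy)phenyl]-3-[4-(benzyloxy)-2-methoxyphenyl]propyl}-5-(2-{2-[4-(benzyloxy)phenyl]-1,3-dioxolan-2-yl}ethyl)-2,4-bis(trimethylsilyloxy)cyclohexa-2,4-diene-1-carboxylate
Product: 19 4-{(R)-1-[4-(benzyloxy)phenyl]-3-[4-(benzyloxy)-2-methoxyphenyl]propyl}-6-(2-{2-[4-(benzyloxy)phenyl]-1,3-dioxolan-2-yl}ethyl)benzene-1,3-diol, via silyloxy dienone ester 18 (not isolated)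
Conditions: Pd(OAc)2 (1.1 equiv), MeCN, rt; Celite filtration, evaporation; then K2CO3, MeOH, rt, argon
Reagents that add atoms: none
Why: Saegusa–Ito oxidation, in which divalent palladium attacks the diene terminus C3 and the carbon-bound palladium enolate loses the syn hydrogen on C2 to leave zerovalent palladium and cross-conjugated dienone 18, cannot form a double bond toward the stereocentre because C1 is quaternary; methoxide then removes the silyl group and the blocking ester as dimethyl carbonate in a retro-Claisen cleavage whose leaving carbanion is the aromatic resorcinolate.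

Step 13
Reactants: 19 4-{(R)-1-[4-(benzyloxy)phenyl]-3-[4-(benzyloxy)-2-methoxyphenyl]propyl}-6-(2-{2-[4-(benzyloxy)phenyl]-1,3-dioxolan-2-yl}ethyl)benzene-1,3-diol
Product: 20 3-{5-[(R)-1-[4-(benzyloxy)phenyl]-3-[4-(benzyloxy)-2-methoxyphenyl]propyl]-2,4-dihydroxyphenyl}-1-[4-(benzyloxy)phenyl]propan-1-one
Conditions: 1 M HCl, THF, rt
Reagents that add atoms: water, O
Why: Acid-catalysed ketal hydrolysis is fast here because the 4-alkoxyphenyl group stabilises the oxocarbenium ion, while the benzyl ethers, the methyl ether and the diarylmethine centre are inert to dilute acid at room temperature.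

Step 14
Reactants: 20 3-{5-[(R)-1-[4-(benzyloxy)phenyl]-3-[4-(benzyloxy)-2-methoxyphenyl]propyl]-2,4-dihydroxyphenyl}-1-[4-(benzyloxy)phenyl]propan-1-one
Product: 21 3-{2,4-dihydroxy-5-[(R)-3-(4-hydroxy-2-methoxyphenyl)-1-(4-hydroxyphenyl)propyl]phenyl}-1-(4-hydroxyphenyl)propan-1-one (CNP0253987.1)
Conditions: H2 (1 atm), 10 % Pd/C, EtOAc/MeOH, rt
Reagents that add atoms: none
Why: Hydrogenolysis of the three benzyl aryl ethers over palladium on carbon should release the target, since the 4-oxygenated aryl ketone is a poor substrate for hydrogenation at one atmosphere, as is usual for dihydrochalcones, provided the reaction is stopped once debenzylation is complete.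

Compound list
1 | 4-bromo-3-methoxyphenol | COc1cc(O)ccc1Br | starting material
2 | 4-(benzyloxy)-1-bromo-2-methoxybenzene | COc1cc(OCc2ccccc2)ccc1Br | intermediate
3 | 3-[4-(benzyloxy)-2-methoxyphenyl]propanal | COc1cc(OCc2ccccc2)ccc1CCC=O | intermediate
4 | methyl (E)-5-[4-(benzyloxy)-2-methoxyphenyl]pent-2-enoate | COC(=O)/C=C/CCc1ccc(OCc2ccccc2)cc1OC | intermediate
5 | 4-(benzyloxy)phenylboronic acid | OB(O)c1ccc(OCc2ccccc2)cc1 | starting material
6 | methyl (S)-3-[4-(benzyloxy)phenyl]-5-[4-(benzyloxy)-2-methoxyphenyl]pentanoate | COc1cc(OCc2ccccc2)ccc1CC[C@H](c1ccc(OCc2ccccc2)cc1)CC(=O)OC | intermediate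
7 | dimethyl 2-{(S)-1-[4-(benzyloxy)phenyl]-3-[4-(benzyloxy)-2-methoxyphenyl]propyl}malonate | COc1cc(OCc2ccccc2)ccc1CC[C@H](c1ccc(OCc2ccccc2)cc1)C(C(=O)OC)C(=O)OC | intermediate
8 | 3-chloro-1-(4-hydroxyphenyl)propan-1-one | O=C(CCCl)c1ccc(O)cc1 | starting material
9 | 1-[4-(benzyloxy)phenyl]-3-chloropropan-1-one | O=C(CCCl)c1ccc(OCc2ccccc2)cc1 | intermediate
10 | 2-[4-(benzyloxy)phenyl]-2-(2-chloroethyl)-1,3-dioxolane | ClCCC1(c2ccc(OCc3ccccc3)cc2)OCCO1 | intermediate
11 | methyl acetoacetate | COC(=O)CC(C)=O | starting material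
12 | methyl 2-acetyl-4-{2-[4-(benzyloxy)phenyl]-1,3-dioxolan-2-yl}butanoate (racemic) | COC(=O)C(CCC1(c2ccc(OCc3ccccc3)cc2)OCCO1)C(C)=O | intermediate
13 | 2-acetyl-4-{2-[4-(benzyloxy)phenyl]-1,3-dioxolan-2-yl}butanoic acid (potassium salt in the flask, not isolated) | OC(=O)C(CCC1(c2ccc(OCc3ccccc3)cc2)OCCO1)C(C)=O | intermediate
14 | 5-{2-[4-(benzyloxy)phenyl]-1,3-dioxolan-2-yl}-3-methylidenepentan-2-one | CC(=O)C(=C)CCC1(c2ccc(OCc3ccccc3)cc2)OCCO1 | intermediate
15 | dimethyl 2-(2-acetyl-4-{2-[4-(benzyloxy)phenyl]-1,3-dioxolan-2-yl}butyl)-2-{(R)-1-[4-(benzyloxy)phenyl]-3-[4-(benzyloxy)-2-methoxyphenyl]propyl}malonate (Michael adduct, not isolated) | COc1cc(OCc2ccccc2)ccc1CC[C@H](c1ccc(OCc2ccccc2)cc1)C(C(=O)OC)(C(=O)OC)CC(CCC1(c2ccc(OCc3ccccc3)cc2)OCCO1)C(C)=O | intermediate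
16 | methyl 1-{(R)-1-[4-(benzyloxy)phenyl]-3-[4-(benzyloxy)-2-methoxyphenyl]propyl}-5-(2-{2-[4-(benzyloxy)phenyl]-1,3-dioxolan-2-yl}ethyl)-2,4-dioxocyclohexane-1-carboxylate (both ring centres unassigned) | COc1cc(OCc2ccccc2)ccc1CC[C@H](c1ccc(OCc2ccccc2)cc1)C1(C(=O)OC)CC(CCC2(c3ccc(OCc4ccccc4)cc3)OCCO2)C(=O)CC1=O | intermediate
17 | methyl 1-{(R)-1-[4-(benzyloxy)phenyl]-3-[4-(benzyloxy)-2-methoxyphenyl]propyl}-5-(2-{2-[4-(benzyloxy)phenyl]-1,3-dioxolan-2-yl}ethyl)-2,4-bis(trimethylsilyloxy)cyclohexa-2,4-diene-1-carboxylate | COc1cc(OCc2ccccc2)ccc1CC[C@H](c1ccc(OCc2ccccc2)cc1)C1(C(=O)OC)CC(CCC2(c3ccc(OCc4ccccc4)cc3)OCCO2)=C(O[Si](C)(C)C)C=C1O[Si](C)(C)C | intermediate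
18 | methyl 1-{(R)-1-[4-(benzyloxy)phenyl]-3-[4-(benzyloxy)-2-methoxyphenyl]propyl}-5-(2-{2-[4-(benzyloxy)phenyl]-1,3-dioxolan-2-yl}ethyl)-4-oxo-2-(trimethylsilyloxy)cyclohexa-2,5-diene-1-carboxylate (not isolated) | COc1cc(OCc2ccccc2)ccc1CC[C@H](c1ccc(OCc2ccccc2)cc1)C1(C(=O)OC)C=C(CCC2(c3ccc(OCc4ccccc4)cc3)OCCO2)C(=O)C=C1O[Si](C)(C)C | intermediate
19 | 4-{(R)-1-[4-(benzyloxy)phenyl]-3-[4-(benzyloxy)-2-methoxyphenyl]propyl}-6-(2-{2-[4-(benzyloxy)phenyl]-1,3-dioxolan-2-yl}ethyl)benzene-1,3-diol | COc1cc(OCc2ccccc2)ccc1CC[C@H](c1ccc(OCc2ccccc2)cc1)c1cc(CCC2(c3ccc(OCc4ccccc4)cc3)OCCO2)c(O)cc1O | intermediate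
20 | 3-{5-[(R)-1-[4-(benzyloxy)phenyl]-3-[4-(benzyloxy)-2-methoxyphenyl]propyl]-2,4-dihydroxyphenyl}-1-[4-(benzyloxy)phenyl]propan-1-one | COc1cc(OCc2ccccc2)ccc1CC[C@H](c1ccc(OCc2ccccc2)cc1)c1cc(CCC(=O)c2ccc(OCc3ccccc3)cc2)c(O)cc1O | intermediate
21 | 3-{2,4-dihydroxy-5-[(R)-3-(4-hydroxy-2-methoxyphenyl)-1-(4-hydroxyphenyl)propyl]phenyl}-1-(4-hydroxyphenyl)propan-1-one | COc1cc(O)ccc1CC[C@H](c1ccc(O)cc1)c1cc(CCC(=O)c2ccc(O)cc2)c(O)cc1O | target

Total step count: 14.
Longest linear sequence: 10 steps (steps 1–5 and 10–14, from 4-bromo-3-methoxyphenol); the enone branch (steps 6–9) joins at step 10.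

Steps most likely to fail

Step 10. The conjugate addition of the crowded, fully substituted malonate anion to the α-branched enone may be slower than methoxide addition to 14 and self-condensation of 14, and an adduct that does form can revert by retro-Michael reaction before the Claisen closure. The fallback sets out from 7 and runs the same annulation with but-3-en-2-one, which is unbranched at its α-carbon, more electrophilic and usable in large excess (NaOMe, MeOH, reflux). Through the acyclic adduct dimethyl 2-{(R)-1-[4-(benzyloxy)phenyl]-3-[4-(benzyloxy)-2-methoxyphenyl]propyl}-2-(3-oxobutyl)malonate F1 this should give the arm-free dione methyl 1-{(R)-1-[4-(benzyloxy)phenyl]-3-[4-(benzyloxy)-2-methoxyphenyl]propyl}-2,4-dioxocyclohexane-1-carboxylate F2. The arm is then introduced by alkylation of the dianion of F2 (LiN(iPr)2, 2.2 equiv, THF/DMPU, −78 to 0 °C), which can form only at ring carbon C3 because C1 is quaternary, with 2-[4-(benzyloxy)phenyl]-2-(2-iodoethyl)-1,3-dioxolane F3, prepared from chloride 10 by halide exchange (NaI, acetone, reflux). The route is rejoined at 16.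

Step 12. After silicon-to-palladium exchange the metal may rest as an oxygen-bound or chelated enolate that never reaches C3, or β-hydride elimination may run toward the side-chain methylene and not into the ring; either way dehydrogenation stalls and the ester cannot leave. The fallback sets out from 16 and replaces palladium by selenium. The dianion of 16 (LiN(iPr)2, 2.2 equiv, THF, −78 °C) is selenenylated at C3 with PhSeBr to give methyl 1-{(R)-1-[4-(benzyloxy)phenyl]-3-[4-(benzyloxy)-2-methoxyphenyl]propyl}-5-(2-{2-[4-(benzyloxy)phenyl]-1,3-dioxolan-2-yl}ethyl)-2,4-dioxo-5-(phenylselanyl)cyclohexane-1-carboxylate F4. Oxidation (H2O2, pyridine, CH2Cl2, 0 °C) gives the corresponding selenoxide F5, whose syn elimination at or below room temperature should give the unsilylated dienone ester methyl 1-{(R)-1-[4-(benzyloxy)phenyl]-3-[4-(benzyloxy)-2-methoxyphenyl]propyl}-5-(2-{2-[4-(benzyloxy)phenyl]-1,3-dioxolan-2-yl}ethyl)-2,4-dioxocyclohex-5-ene-1-carboxylate F6. Treatment of F6 with K2CO3 in MeOH removes the ester as before and rejoins the route at 19.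

Step 2. Oxidative addition of the electron-rich, ortho-substituted aryl bromide may be slow under ligand-free conditions, so that palladium black separates, the aldehyde is lost to aldol condensation at the temperature then required, and some branched 2-arylpropanal forms by the other insertion regiochemistry. The fallback sets out from 2 and uses organolithium chemistry. Bromine–lithium exchange (n-BuLi, THF, −78 °C) gives [4-(benzyloxy)-2-methoxyphenyl]lithium F7, which opens oxetane in the presence of BF3·OEt2 to 3-[4-(benzyloxy)-2-methoxyphenyl]propan-1-ol F8. Dess–Martin oxidation (CH2Cl2, rt) of F8 rejoins the route at 3.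

Further compounds
F1 | step 10 | dimethyl 2-{(R)-1-[4-(benzyloxy)phenyl]-3-[4-(benzyloxy)-2-methoxyphenyl]propyl}-2-(3-oxobutyl)malonate | COc1cc(OCc2ccccc2)ccc1CC[C@H](c1ccc(OCc2ccccc2)cc1)C(C(=O)OC)(C(=O)OC)CCC(C)=O
F2 | step 10 | methyl 1-{(R)-1-[4-(benzyloxy)phenyl]-3-[4-(benzyloxy)-2-methoxyphenyl]propyl}-2,4-dioxocyclohexane-1-carboxylate | COc1cc(OCc2ccccc2)ccc1CC[C@H](c1ccc(OCc2ccccc2)cc1)C1(C(=O)OC)CCC(=O)CC1=O
F3 | step 10 | 2-[4-(benzyloxy)phenyl]-2-(2-iodoethyl)-1,3-dioxolane | ICCC1(c2ccc(OCc3ccccc3)cc2)OCCO1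
F4 | step 12 | methyl 1-{(R)-1-[4-(benzyloxy)phenyl]-3-[4-(benzyloxy)-2-methoxyphenyl]propyl}-5-(2-{2-[4-(benzyloxy)phenyl]-1,3-dioxolan-2-yl}ethyl)-2,4-dioxo-5-(phenylselanyl)cyclohexane-1-carboxylate | COc1cc(OCc2ccccc2)ccc1CC[C@H](c1ccc(OCc2ccccc2)cc1)C1(C(=O)OC)CC(CCC2(c3ccc(OCc4ccccc4)cc3)OCCO2)([Se]c2ccccc2)C(=O)CC1=O
F5 | step 12 | methyl 1-{(R)-1-[4-(benzyloxy)phenyl]-3-[4-(benzyloxy)-2-methoxyphenyl]propyl}-5-(2-{2-[4-(benzyloxy)phenyl]-1,3-dioxolan-2-yl}ethyl)-2,4-dioxo-5-(phenylseleninyl)cyclohexane-1-carboxylate | COc1cc(OCc2ccccc2)ccc1CC[C@H](c1ccc(OCc2ccccc2)cc1)C1(C(=O)OC)CC(CCC2(c3ccc(OCc4ccccc4)cc3)OCCO2)([Se](=O)c2ccccc2)C(=O)CC1=O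
F6 | step 12 | methyl 1-{(R)-1-[4-(benzyloxy)phenyl]-3-[4-(benzyloxy)-2-methoxyphenyl]propyl}-5-(2-{2-[4-(benzyloxy)phenyl]-1,3-dioxolan-2-yl}ethyl)-2,4-dioxocyclohex-5-ene-1-carboxylate | COc1cc(OCc2ccccc2)ccc1CC[C@H](c1ccc(OCc2ccccc2)cc1)C1(C(=O)OC)C=C(CCC2(c3ccc(OCc4ccccc4)cc3)OCCO2)C(=O)CC1=O
F7 | step 2 | [4-(benzyloxy)-2-methoxyphenyl]lithium | [Li]c1ccc(OCc2ccccc2)cc1OC
F8 | step 2 | 3-[4-(benzyloxy)-2-methoxyphenyl]propan-1-ol | COc1cc(OCc2ccccc2)ccc1CCCO
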